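The key step closes ring A of the 7‑methoxycoumarin (unit A) from a squaric acid derivative, so the crowded diaryl ether is never formed at an arene carbon. The three contiguous oxygen‑bearing carbons of the four‑membered ring become C7 (OMe), C8 (O‑aryl) and C8a (ring oxygen) of ring A. The precursor is a 4‑chloro‑3‑methoxycyclobutenone that carries the dibenzylated 5,7‑dioxygenated coumarin (unit B) as its 2‑aryloxy group. In one operation, a Stille coupling with a stannyl dienoate, 4π ring opening and 6π ring closure create C5–C6 and C4a–C8a and deliver the 2‑hydroxycinnamate of unit A. Sensitized alkene isomerization with lactonization, then debenzylation, finish the target.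

Key step: step 10

Assumption: coumarin numbering is used for both halves; squaric acid dichloride 6 is taken as purchasable (otherwise one extra step from squaric acid with oxalyl chloride and cat. DMF).

Step 1
Reactants: 1 5,7-dihydroxycoumarin
Product: 2 5,7-bis(benzyloxy)-2H-chromen-2-one
Conditions: BnBr, K2CO3, DMF, 60 °C
Reagents that add atoms: benzyl bromide, BrCc1ccccc1
Why: Williamson etherification of the two acidic phenols with a mild carbonate base, under which the coumarin lactone is untouched in dry DMF.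

Step 2
Reactants: 2 5,7-bis(benzyloxy)-2H-chromen-2-one
Product: 3 5,7-bis(benzyloxy)-2-oxo-2H-chromene-8-carbaldehyde
Conditions: POCl3, DMF, 0 → 70 °C; then H2O, 0 °C → rt
Reagents that add atoms: N,N-dimethylformamide, CN(C)C=O; water, O
Why: Vilsmeier–Haack formylation should go to C8, which is para to the 5‑benzyloxy and ortho to the 7‑benzyloxy group and less shielded than C6 between two benzyloxy groups (the same site preference is seen in acylations of 5,7‑dioxygenated coumarins).

Step 3
Reactants: 3 5,7-bis(benzyloxy)-2-oxo-2H-chromene-8-carbaldehyde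
Product: 5 5,7-bis(benzyloxy)-8-hydroxy-2H-chromen-2-one, via aryl formate 4 (not isolated)
Conditions: mCPBA, CH2Cl2, 0 °C → rt; then Et3N (cat.), MeOH, rt
Reagents that add atoms: 3-chloroperoxybenzoic acid, OOC(=O)c1cccc(Cl)c1
Why: Baeyer–Villiger (Dakin‑type) oxidation in which the electron‑rich, doubly ortho‑oxygenated aryl group migrates to give formate 4, which is cleaved by base‑catalysed methanolysis; the electron‑poor C3=C4 bond of the coumarin is inert to the peracid.

Step 4
Reactants: 6 squaric acid dichloride (3,4-dichlorocyclobut-3-ene-1,2-dione)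
Product: 7 3-chloro-4-methoxycyclobut-3-ene-1,2-dione
Conditions: MeOH (1.0 equiv), CH2Cl2, 0 °C → rt
Reagents that add atoms: methanol, CO
Why: Alcoholysis of a vinylogous acid chloride (addition–elimination), which should stop after one substitution because the methoxy donor deactivates the remaining C–Cl carbon.

Step 5
Reactants: 5 5,7-bis(benzyloxy)-8-hydroxy-2H-chromen-2-one; 7 3-chloro-4-methoxycyclobut-3-ene-1,2-dione
Product: 8 3-{[5,7-bis(benzyloxy)-2-oxo-2H-chromen-8-yl]oxy}-4-methoxycyclobut-3-ene-1,2-dione
Conditions: iPr2NEt, CH2Cl2, −78 → 0 °C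
Reagents that add atoms: none
Why: Addition–elimination of the phenoxide at the chlorine‑bearing carbon of the vinylogous acid chloride; chloride is by far the better leaving group, so the exchange is irreversible (a phenol would not displace methoxide from a methyl squarate), the methoxy group is kept, and the hindered O–aryl bond is made at an unhindered sp2 carbon and not at the di‑ortho‑substituted arene.

Step 6
Reactants: 8 3-{[5,7-bis(benzyloxy)-2-oxo-2H-chromen-8-yl]oxy}-4-methoxycyclobut-3-ene-1,2-dione
Product: 9 racemic 2-{[5,7-bis(benzyloxy)-2-oxo-2H-chromen-8-yl]oxy}-4-hydroxy-3-methoxycyclobut-2-en-1-one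
Conditions: LiAlH(OtBu)3 (1.05 equiv), THF, −78 °C
Reagents that add atoms: none
Why: 1,2‑Reduction of a squarate carbonyl by the bulky, mild hydride LiAlH(OtBu)3, which should choose the carbonyl conjugated through the ring double bond with the weaker aryloxy donor (and flanked by the small methoxy carbon), leaving the stronger vinylogous methyl ester and the coumarin lactone intact; the new carbinol centre forms as a racemate and is later lost.

Step 7
Reactants: 9 racemic 2-{[5,7-bis(benzyloxy)-2-oxo-2H-chromen-8-yl]oxy}-4-hydroxy-3-methoxycyclobut-2-en-1-one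
Product: 10 racemic 2-{[5,7-bis(benzyloxy)-2-oxo-2H-chromen-8-yl]oxy}-4-chloro-3-methoxycyclobut-2-en-1-one
Conditions: PPh3, hexachloroacetone, CH2Cl2, −20 → 0 °C
Reagents that add atoms: hexachloroacetone, ClC(Cl)(Cl)C(=O)C(Cl)(Cl)Cl
Why: Appel‑type chlorination under neutral conditions, in which chloride displaces the oxyphosphonium group by SN2 at the α‑keto, allylic carbon without ionization and hence without allylic transposition; the stereocentre is racemic.

Step 8
Reactants: 11 propargyl alcohol; 12 tributyltin hydride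
Product: 13 (E)-3-(tributylstannyl)prop-2-en-1-ol
Conditions: AIBN (cat.), neat, 80 °C
Reagents that add atoms: none
Why: Radical hydrostannation of the terminal alkyne, where reversible stannyl‑radical addition at 80 °C equilibrates the adducts towards the (E)‑β‑stannyl alkene, which is separated from minor isomers by chromatography.

Step 9
Reactants: 13 (E)-3-(tributylstannyl)prop-2-en-1-ol
Product: 15 methyl (2E,4E)-5-(tributylstannyl)penta-2,4-dienoate, via stannylpropenal 14 (not isolated)
Conditions: MnO2, Ph3P=CHCO2Me, CH2Cl2, rt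
Reagents that add atoms: methyl (triphenylphosphoranylidene)acetate, COC(=O)C=P(c1ccccc1)(c1ccccc1)c1ccccc1
Why: Tandem allylic oxidation–Wittig olefination: MnO2 oxidizes the allylic alcohol to aldehyde 14, which is trapped at once by the stabilized ylide to give the new double bond with E geometry, the vinyl–tin bond being inert to both reagents.

Step 10
Reactants: 10 racemic 2-{[5,7-bis(benzyloxy)-2-oxo-2H-chromen-8-yl]oxy}-4-chloro-3-methoxycyclobut-2-en-1-one; 15 methyl (2E,4E)-5-(tributylstannyl)penta-2,4-dienoate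
Product: 19 methyl (E)-3-(3-{[5,7-bis(benzyloxy)-2-oxo-2H-chromen-8-yl]oxy}-2-hydroxy-4-methoxyphenyl)acrylate, via dienylcyclobutenone 16 (not isolated), via dienylketene 17 (not isolated), via cyclohexadienone 18 (not isolated)
Conditions: PdCl2(PhCN)2 (5 mol %), tri(2-furyl)phosphine (10 mol %), dioxane, 50 °C then 100 °C
Reagents that add atoms: none
Why: PdCl2(PhCN)2 is reduced by the stannane to zerovalent palladium, which inserts into the allylic, α‑keto C–Cl bond of 10; transmetalation from tin and reductive elimination join the dienyl group to cyclobutenone C4 (Stille coupling, forming C5–C6 of ring A) to give 16. On warming, 16 undergoes conrotatory 4π ring opening to dienylketene 17, which closes ring A by a thermal disrotatory 6π‑electrocyclization between the ketene carbon and the far carbon of the first alkene (C8a–C4a), and dienone 18 tautomerizes to the phenol. The closest known reaction type is the palladium‑catalysed coupling of 4‑chlorocyclobutenones with alkenylstannanes with in situ benzannulation to phenols. No stereocentre remains, since the transient sp3 carbons of 16 and 18 are lost on aromatization, and the E acrylate geometry is inherited from 15 because that double bond is a spectator. The step needs bond formation at C4 and not at the other allyl terminus C2, which the fully substituted, aryloxy‑bearing C2 and the retained vinylogous‑ester conjugation in 16 should secure; the phenol position next to the aryloxy carbon is fixed by the location of the carbonyl in 10. Ring opening is reversible, so ketene rotated outward that cannot cyclize returns to 16 and is funnelled through the productive inward isomer.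

Step 11
Reactants: 19 methyl (E)-3-(3-{[5,7-bis(benzyloxy)-2-oxo-2H-chromen-8-yl]oxy}-2-hydroxy-4-methoxyphenyl)acrylate
Product: 21 8-{[5,7-bis(benzyloxy)-2-oxo-2H-chromen-8-yl]oxy}-7-methoxy-2H-chromen-2-one, via Z-cinnamate 20 (not isolated)
Conditions: fac-Ir(ppy)3 (1 mol %), blue LEDs (450 nm), MeCN (0.01 M), rt
Reagents that add atoms: none
Why: Triplet energy transfer from the visible‑light‑excited iridium sensitizer isomerizes the cinnamate to its Z isomer (contra‑thermodynamic E→Z photoisomerization), which is removed by spontaneous lactonization onto the neighbouring phenol with loss of methanol; neither coumarin absorbs at 450 nm and their triplet energies lie above that of the sensitizer, so coumarin [2+2] photodimerization is avoided.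

Step 12
Reactants: 21 8-{[5,7-bis(benzyloxy)-2-oxo-2H-chromen-8-yl]oxy}-7-methoxy-2H-chromen-2-one
Product: 22 8-[(5,7-dihydroxy-2-oxo-2H-chromen-8-yl)oxy]-7-methoxy-2H-chromen-2-one
Conditions: BCl3, pentamethylbenzene, CH2Cl2, −78 °C
Reagents that add atoms: none
Why: Lewis‑acid cleavage of the two aryl benzyl ethers by BCl3 at low temperature with pentamethylbenzene as a non‑basic benzyl cation scavenger, conditions under which the aryl methyl ether, the diaryl ether and both lactones survive and which avoid the reduction of the coumarin C3=C4 bonds that hydrogenolysis would risk.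

Compound list
1 | 5,7-dihydroxy-2H-chromen-2-one (5,7-dihydroxycoumarin) | Oc1cc(O)c2ccc(=O)oc2c1 | starting material
2 | 5,7-bis(benzyloxy)-2H-chromen-2-one | O=c1ccc2c(OCc3ccccc3)cc(OCc3ccccc3)cc2o1 | intermediate
3 | 5,7-bis(benzyloxy)-2-oxo-2H-chromene-8-carbaldehyde | O=Cc1c(OCc2ccccc2)cc(OCc2ccccc2)c2ccc(=O)oc12 | intermediate
4 | 5,7-bis(benzyloxy)-2-oxo-2H-chromen-8-yl formate | O=COc1c(OCc2ccccc2)cc(OCc2ccccc2)c2ccc(=O)oc12 | intermediate (not isolated)
5 | 5,7-bis(benzyloxy)-8-hydroxy-2H-chromen-2-one | Oc1c(OCc2ccccc2)cc(OCc2ccccc2)c2ccc(=O)oc12 | intermediate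
6 | 3,4-dichlorocyclobut-3-ene-1,2-dione (squaric acid dichloride) | ClC1=C(Cl)C(=O)C1=O | starting material
7 | 3-chloro-4-methoxycyclobut-3-ene-1,2-dione | COC1=C(Cl)C(=O)C1=O | intermediate
8 | 3-{[5,7-bis(benzyloxy)-2-oxo-2H-chromen-8-yl]oxy}-4-methoxycyclobut-3-ene-1,2-dione | COC1=C(Oc2c(OCc3ccccc3)cc(OCc3ccccc3)c3ccc(=O)oc23)C(=O)C1=O | intermediate
9 | racemic 2-{[5,7-bis(benzyloxy)-2-oxo-2H-chromen-8-yl]oxy}-4-hydroxy-3-methoxycyclobut-2-en-1-one | COC1=C(Oc2c(OCc3ccccc3)cc(OCc3ccccc3)c3ccc(=O)oc23)C(=O)C1O | intermediate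
10 | racemic 2-{[5,7-bis(benzyloxy)-2-oxo-2H-chromen-8-yl]oxy}-4-chloro-3-methoxycyclobut-2-en-1-one | COC1=C(Oc2c(OCc3ccccc3)cc(OCc3ccccc3)c3ccc(=O)oc23)C(=O)C1Cl | intermediate
11 | prop-2-yn-1-ol (propargyl alcohol) | C#CCO | starting material
12 | tributyltin hydride | CCCC[SnH](CCCC)CCCC | starting material
13 | (E)-3-(tributylstannyl)prop-2-en-1-ol | CCCC[Sn](CCCC)(CCCC)/C=C/CO | intermediate
14 | (E)-3-(tributylstannyl)prop-2-enal | CCCC[Sn](CCCC)(CCCC)/C=C/C=O | intermediate (not isolated)
15 | methyl (2E,4E)-5-(tributylstannyl)penta-2,4-dienoate | CCCC[Sn](CCCC)(CCCC)/C=C/C=C/C(=O)OC | intermediate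
16 | racemic methyl (2E,4E)-5-(3-{[5,7-bis(benzyloxy)-2-oxo-2H-chromen-8-yl]oxy}-2-methoxy-4-oxocyclobut-2-en-1-yl)penta-2,4-dienoate | COC(=O)/C=C/C=C/C1C(OC)=C(Oc2c(OCc3ccccc3)cc(OCc3ccccc3)c3ccc(=O)oc23)C1=O | intermediate (not isolated)
17 | methyl (2E,4E,6E)-8-{[5,7-bis(benzyloxy)-2-oxo-2H-chromen-8-yl]oxy}-7-methoxy-9-oxonona-2,4,6,8-tetraenoate (dienylketene, C5 and C8 cis across C6=C7) | COC(=O)/C=C/C=C/C=C(\C(Oc1c(OCc2ccccc2)cc(OCc2ccccc2)c2ccc(=O)oc12)=C=O)OC | intermediate (not isolated)
18 | racemic methyl (E)-3-(3-{[5,7-bis(benzyloxy)-2-oxo-2H-chromen-8-yl]oxy}-4-methoxy-2-oxocyclohexa-3,5-dien-1-yl)acrylate | COC(=O)/C=C/C1C=CC(OC)=C(Oc2c(OCc3ccccc3)cc(OCc3ccccc3)c3ccc(=O)oc23)C1=O | intermediate (not isolated)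
19 | methyl (E)-3-(3-{[5,7-bis(benzyloxy)-2-oxo-2H-chromen-8-yl]oxy}-2-hydroxy-4-methoxyphenyl)acrylate | COC(=O)/C=C/c1ccc(OC)c(Oc2c(OCc3ccccc3)cc(OCc3ccccc3)c3ccc(=O)oc23)c1O | intermediate
20 | methyl (Z)-3-(3-{[5,7-bis(benzyloxy)-2-oxo-2H-chromen-8-yl]oxy}-2-hydroxy-4-methoxyphenyl)acrylate | COC(=O)/C=C\c1ccc(OC)c(Oc2c(OCc3ccccc3)cc(OCc3ccccc3)c3ccc(=O)oc23)c1O | intermediate (not isolated)
21 | 8-{[5,7-bis(benzyloxy)-2-oxo-2H-chromen-8-yl]oxy}-7-methoxy-2H-chromen-2-one | COc1ccc2ccc(=O)oc2c1Oc1c(OCc2ccccc2)cc(OCc2ccccc2)c2ccc(=O)oc12 | intermediate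
22 | 8-[(5,7-dihydroxy-2-oxo-2H-chromen-8-yl)oxy]-7-methoxy-2H-chromen-2-one | COc1ccc2ccc(=O)oc2c1Oc1c(O)cc(O)c2ccc(=O)oc12 | target

Total step count: 12. Longest linear sequence: 9 steps (steps 1, 2, 3, 5, 6, 7, 10, 11, 12).

Steps most likely to fail

Step 10. The coupling may attach the dienyl group at the aryloxy‑bearing allyl terminus (allylic transposition). The electron‑poor dienylstannane may also transmetalate too slowly, or the extended ketene may be intercepted or oligomerize before the electrocyclization. Fallback: chlorocyclobutenone 10 would be coupled under the same catalysis (PdCl2(PhCN)2, tri(2-furyl)phosphine, dioxane, 50 → 100 °C) with tributyl(vinyl)stannane, the simplest and best‑precedented partner of this benzannulation. This should give 5,7-bis(benzyloxy)-8-(2-hydroxy-6-methoxyphenoxy)-2H-chromen-2-one F1. Magnesium‑mediated ortho‑formylation (MgCl2, Et3N, paraformaldehyde, MeCN, reflux), for which only one ortho position of the new phenol is free, would give 3-{[5,7-bis(benzyloxy)-2-oxo-2H-chromen-8-yl]oxy}-2-hydroxy-4-methoxybenzaldehyde F2. Wittig olefination with Ph3P=CHCO2Me (CH2Cl2, rt) would then return to cinnamate 19.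

Step 7. The activated hydroxyl may ionize and chloride may return at the aryloxy‑bearing carbon (allylic transposition), which would end in loss of the aryloxy group. Fallback: alcohol 9 would be acylated (methyl chloroformate, pyridine, CH2Cl2, 0 °C) to racemic 3-{[5,7-bis(benzyloxy)-2-oxo-2H-chromen-8-yl]oxy}-2-methoxy-4-oxocyclobut-2-en-1-yl methyl carbonate F3, with no substitution at carbon. Zerovalent palladium (Pd2(dba)3, tri(2-furyl)phosphine, dioxane, 50 → 100 °C) would ionize the allylic carbonate with loss of CO2. The methoxide set free activates stannane 15 for a neutral Stille‑type allylic coupling, and the same ring opening and ring closure through 16, 17 and 18 would return to cinnamate 19.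

Step 6. The hydride may discriminate poorly between the two carbonyl groups, or attack in conjugate fashion with expulsion of the aryloxide. Fallback: phenol 5 (2 equiv) and dichloride 6 (iPr2NEt, CH2Cl2, −78 → 0 °C) would give the symmetrical 3,4-bis{[5,7-bis(benzyloxy)-2-oxo-2H-chromen-8-yl]oxy}cyclobut-3-ene-1,2-dione F4, whose two carbonyls are equivalent. LiAlH(OtBu)3 (THF, −78 °C) would give racemic 2,3-bis{[5,7-bis(benzyloxy)-2-oxo-2H-chromen-8-yl]oxy}-4-hydroxycyclobut-2-en-1-one F5. Methanolysis (MeOH, cat. Et3N, 0 °C) exchanges only the β‑aryloxy group of this vinylogous aryl ester by addition–elimination, which returns to alcohol 9 with unambiguous regiochemistry and releases one equivalent of 5 for re‑use.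

Further compounds
F1 | step 10 | 5,7-bis(benzyloxy)-8-(2-hydroxy-6-methoxyphenoxy)-2H-chromen-2-one | COc1cccc(O)c1Oc1c(OCc2ccccc2)cc(OCc2ccccc2)c2ccc(=O)oc12
F2 | step 10 | 3-{[5,7-bis(benzyloxy)-2-oxo-2H-chromen-8-yl]oxy}-2-hydroxy-4-methoxybenzaldehyde | COc1ccc(C=O)c(O)c1Oc1c(OCc2ccccc2)cc(OCc2ccccc2)c2ccc(=O)oc12
F3 | step 7 | racemic 3-{[5,7-bis(benzyloxy)-2-oxo-2H-chromen-8-yl]oxy}-2-methoxy-4-oxocyclobut-2-en-1-yl methyl carbonate | COC(=O)OC1C(OC)=C(Oc2c(OCc3ccccc3)cc(OCc3ccccc3)c3ccc(=O)oc23)C1=O
F4 | step 6 | 3,4-bis{[5,7-bis(benzyloxy)-2-oxo-2H-chromen-8-yl]oxy}cyclobut-3-ene-1,2-dione | O=C1C(=O)C(Oc2c(OCc3ccccc3)cc(OCc3ccccc3)c3ccc(=O)oc23)=C1Oc1c(OCc2ccccc2)cc(OCc2ccccc2)c2ccc(=O)oc12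
F5 | step 6 | racemic 2,3-bis{[5,7-bis(benzyloxy)-2-oxo-2H-chromen-8-yl]oxy}-4-hydroxycyclobut-2-en-1-one | OC1C(=O)C(Oc2c(OCc3ccccc3)cc(OCc3ccccc3)c3ccc(=O)oc23)=C1Oc1c(OCc2ccccc2)cc(OCc2ccccc2)c2ccc(=O)oc12
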